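Labdane numbering is used: ring A = C1–C5/C10, ring B = C5–C10. The retrosynthesis cuts, in order, the C13(16),C14 diene (back to a C13 alkyne), the acetate, C8–O/C17 and C6–O (two epoxides built around a C8 ketone), C11–C12, C9–C11, then C3–C4 (ring A), C10–C1 and C4–C5.
Forward: ring B is bought as 2-methylcyclohex-2-enone (C9=O, C10–CH3). A Johnson–Claisen shift puts the C4/C18/C19 propanoate arm on C5, a conjugate allylation puts C1–C3 on C10, and ring A is closed last by joining C3 to C4. The C8 ketone then serves to build C9–C11–C13, 6-OH and 8-OH/C17.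
Enabling feature: C4 is the α-carbon of the oxidised carbon C18 and is bonded to the ring-fusion methine C5–H, while C3 ends a three-carbon chain on the neighbouring quaternary C10. As the ester enolate C4=C18, C4 is planar, nucleophilic and locked against C5–H, so one C–C bond closes ring A and fixes its hardest centre.
Stereochemistry: one reagent-controlled step (CBS reduction, C9 carbinol) sets C5 by suprafacial [3,3] transfer, then C10 by anti conjugate addition, then C4 by allylic strain in the ring closure. C9 comes from protonation/equilibration to the equatorial chain. C6 and C8 come from epoxidation on the face opposite the axial methyl groups C19 and C20.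

Key step: step 6

Remark on notation: "up" and "down" refer to the usual drawing (ring A left, ring B right, C10 at the top of the shared bond). In the target 5-H, 9-H, C18, 6-OH and 8-OH are up; C19, C20, C17 and the C9 chain are down; this is (4S,5S,6R,8S,9S,10R).
Remark on the chemistry: compounds 5, 6, 8 and 9 are carried as mixtures of epimers at C4 (the ester α-carbon), which step 6 planarises. Their SMILES leave this centre open.

Step 1
Reactants: 1 2-methylcyclohex-2-en-1-one
Product: 2 (1R)-2-methylcyclohex-2-en-1-ol
Conditions: (S)-2-methyl-CBS-oxazaborolidine (10 mol %), BH3·SMe2 (0.6 equiv), THF, −20 °C; MeOH, then H2O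
Reagents that add atoms: none
Why: Corey–Bakshi–Shibata reduction, in which the methyl-bearing alkene arm acts as the large group, so hydride delivery should set the C9 carbinol as R (C–O down).

Step 2
Reactants: 2 (1R)-2-methylcyclohex-2-en-1-ol; 3 triethyl orthopropionate
Product: 5 ethyl 2-[(1R)-2-methylcyclohex-2-en-1-yl]propanoate, via mixed ketene acetal 4 (not isolated)
Conditions: 3 (5 equiv), EtCO2H (5 mol %), 140 °C, EtOH distilled off
Reagents that add atoms: triethyl orthopropionate CCC(OCC)(OCC)OCC
Why: Johnson–Claisen rearrangement, in which the suprafacial [3,3] shift of 4 across the ring face bearing the C9–O bond forms C4–C5 (C4 down, 5-H up), transfers the C9 configuration to C5 and moves the alkene to C9=C10.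

Step 3
Reactants: 5 ethyl 2-[(1R)-2-methylcyclohex-2-en-1-yl]propanoate
Product: 6 ethyl 2-[(1R)-2-methyl-4-oxocyclohex-2-en-1-yl]propanoate
Conditions: Pd(OH)2/C (5 mol %), t-BuOOH (5 equiv), K2CO3 (0.25 equiv), CH2Cl2, 4 °C
Reagents that add atoms: tert-butyl hydroperoxide CC(C)(C)OO
Why: Palladium-catalysed tert-butylperoxy-radical allylic oxidation should convert the only ring methylene allylic to the trisubstituted alkene (C8) into the ketone, giving the 3-methylcyclohexenone needed for step 4 without touching C5.

Step 4
Reactants: 6 ethyl 2-[(1R)-2-methyl-4-oxocyclohex-2-en-1-yl]propanoate; 7 allyltrimethylsilane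
Product: 8 ethyl 2-[(1R,2S)-2-allyl-2-methyl-4-oxocyclohexyl]propanoate (allyl up on C10, trans to the propanoate arm on C5; 10-CH3 down)
Conditions: TiCl4 (1.5 equiv), 7 (1.5 equiv), CH2Cl2, −78 °C; H2O
Reagents that add atoms: allyltrimethylsilane C=CC[Si](C)(C)C
Why: Hosomi–Sakurai conjugate allylation, a standard route to a quaternary β-carbon; allylic 1,2-strain with the C10 methyl group holds the C5 arm pseudoaxial and the silane attacks C10 axially on the opposite face, so C1 ends trans to C4.

Step 5
Reactants: 8 ethyl 2-[(1R,2S)-2-allyl-2-methyl-4-oxocyclohexyl]propanoate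
Product: 9 ethyl 2-[(1R,2S)-2-(3-bromopropyl)-2-methyl-4-oxocyclohexyl]propanoate
Conditions: HBr (g), dibenzoyl peroxide (5 mol %), hexane, 0 °C, light
Reagents that add atoms: hydrogen bromide Br
Why: Peroxide-initiated radical (anti-Markovnikov) hydrobromination puts bromine on the terminal carbon C3 and so reverses the polarity of the alkene terminus, while ketone and ester are inert to the bromine-atom chain.

Step 6
Reactants: 9 ethyl 2-[(1R,2S)-2-(3-bromopropyl)-2-methyl-4-oxocyclohexyl]propanoate
Product: 11 trans-decalone ester (ethyl 4,10-dimethyl-8-oxodecalin-4-carboxylate in labdane numbering; 5-H up; 10-CH3 and 4-CH3 down and axial; CO2Et up and equatorial), via dilithium bis-enolate 10 (not isolated)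
Conditions: LiN(i-Pr)2 (2.3 equiv), THF (0.01 M), −78 °C; DMPU (4 equiv), −78 → 0 °C; H2O
Reagents that add atoms: none
Why: The first equivalent of LiN(i-Pr)2 removes the least hindered ketone proton (C7–H) and the second the ester α-proton (C4–H), and on warming only the more basic ester enolate displaces bromide at C3, an intramolecular ester-enolate alkylation of well-known type. Ring A closes in the 6-(enolexo)-exo-tet mode through a chair in which C1 (on C10) and C4 (on C5) stay diequatorial on ring B, so the trans ring fusion written into 9 by step 4 is carried over unchanged. The new quaternary centre C4 is controlled by allylic 1,3-strain: the planar C4=C18 enolate eclipses C5–H, which places C19 between C6 and C10 and lets C3, tethered to C10, reach only one enolate face, so C18 ends equatorial (up) and C19 axial, syn to C20. The step needs selectivity between two enolates: the ketone is masked in the flask as its C7 enolate, whose carbon could reach C3 only through a bridged seven-membered ring, and the C9 enolate, which could close a cyclopentane, is disfavoured kinetically by the adjacent quaternary C10. High dilution suppresses intermolecular alkylation.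

Step 7
Reactants: 11 trans-decalone ester
Product: 12 decalin enone ester (C6=C7–C8=O; other centres as in 11)
Conditions: Pd(OCOCF3)2 (5 mol %), DMSO (10 mol %), O2 (1 atm), AcOH, 80 °C
Reagents that add atoms: none
Why: Aerobic palladium-catalysed α,β-dehydrogenation of a cyclohexanone (palladium enolate, then β-hydride elimination) can only desaturate C6–C7, because C10 carries no hydrogen.

Step 8
Reactants: 12 decalin enone ester; 13 N,N-dimethylmethyleneiminium iodide (Eschenmoser's salt)
Product: 16 cross-conjugated dienone ester with exocyclic C9=C11H2, via Mannich base 14 (not isolated), via methiodide 15 (not isolated)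
Conditions: LiN(i-Pr)2 (1.1 equiv), THF, −78 °C; 13, −78 °C → rt; MeI (5 equiv), rt; sat. aq. NaHCO3, CH2Cl2, rt
Reagents that add atoms: N,N-dimethylmethyleneiminium iodide C[N+](C)=C.[I-]; iodomethane CI (its atoms stay only in 15)
Why: Kinetic α′-deprotonation of the enone can only occur at C9, and Mannich reaction with the preformed iminium salt followed by quaternisation and E1cB loss of trimethylamine is the standard α-methylenation sequence.

Step 9
Reactants: 16 cross-conjugated dienone ester; 17 tributyl(propa-1,2-dienyl)stannane
Product: 18 9-(but-3-ynyl) enone ester (9-H up, chain down and equatorial; C6=C7–C8=O)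
Conditions: TiCl4 (1.2 equiv), 17 (1.3 equiv), CH2Cl2, −78 °C; aq. NaHCO3
Reagents that add atoms: tributyl(propa-1,2-dienyl)stannane C=C=C[Sn](CCCC)(CCCC)CCCC
Why: Lewis acid-mediated conjugate propargylation with an allenylstannane (SE2′), in which the allene CH2 terminus attacks the unhindered exocyclic terminus C11; protonation of the titanium dienolate at C9 from the face opposite C20 (expected also to be the thermodynamic outcome) should leave the chain equatorial.

Step 10
Reactants: 18 9-(but-3-ynyl) enone ester
Product: 19 6,7-epoxy-8-ketone (epoxide oxygen up)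
Conditions: 30% H2O2, NaOH (0.5 equiv), MeOH, 0 °C
Reagents that add atoms: hydrogen peroxide OO
Why: Weitz–Scheffer nucleophilic epoxidation, in which hydroperoxide adds to C6 on the upper face because the lower face is closed by the axial methyl groups C19 and C20; this sets the C6–O bond up, and alkyne and hindered ester are inert.

Step 11
Reactants: 19 6,7-epoxy-8-ketone
Product: 20 6-hydroxy-8-ketone (6-OH up and equatorial)
Conditions: SmI2 (2.5 equiv), THF–MeOH, −90 °C
Reagents that add atoms: none
Why: Samarium diiodide reduction of an α,β-epoxy ketone, in which the ketyl cleaves the Cα–O bond (C7–O) far faster than it could add to the alkyne; protonation of the enolate gives the β-hydroxy ketone with C6 untouched.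

Step 12
Reactants: 20 6-hydroxy-8-ketone
Product: 21 6-hydroxy-8(17)-ene (exocyclic C8=C17H2)
Conditions: Zn, CH2Br2, TiCl4 (reagent aged at 5 °C), THF–CH2Cl2, 0 °C → rt
Reagents that add atoms: dibromomethane BrCBr
Why: Lombardo methylenation with the non-basic gem-dizinc/titanium reagent should convert the hindered, elimination-prone β-hydroxy ketone into the exocyclic alkene without retro-aldol cleavage or dehydration.

Step 13
Reactants: 21 6-hydroxy-8(17)-ene
Product: 22 8,17-spiro-epoxide (C8–O up and equatorial, C17 down and axial)
Conditions: mCPBA (1.1 equiv), CH2Cl2, 0 °C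
Reagents that add atoms: 3-chloroperoxybenzoic acid O=C(OO)c1cccc(Cl)c1
Why: Prilezhaev epoxidation, in which the 1,1-disubstituted alkene reacts far faster than the terminal alkyne and the peracid approaches from the equatorial upper side, hydrogen-bonded to 6-OH and away from axial C20, as is usual for labd-8(17)-enes.

Step 14
Reactants: 22 8,17-spiro-epoxide
Product: 23 alkyne triol (6-OH, 8-OH and C18H2OH; 8-CH3 axial and down)
Conditions: LiAlH4 (5 equiv), THF, 0 °C → reflux; aqueous work-up
Reagents that add atoms: none
Why: Hydride opens the spiro-epoxide at its unsubstituted carbon C17, leaving the equatorial tertiary 8-OH and an axial methyl group, and the same reagent reduces the neopentyl ester to the C18 primary alcohol.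

Step 15
Reactants: 23 alkyne triol
Product: 24 alkyne diol 18-acetate
Conditions: Ac2O (1.05 equiv), pyridine, CH2Cl2, 0 °C
Reagents that add atoms: acetic anhydride CC(=O)OC(C)=O
Why: Rate-controlled acylation, in which the primary C18 hydroxyl should be acetylated well before the flanked secondary 6-OH and the tertiary 8-OH.

Step 16
Reactants: 24 alkyne diol 18-acetate; 25 ethylene
Product: 26 target, (4S,5S,6R,8S,9S,10R)-18-acetoxylabda-13(16),14-diene-6,8-diol
Conditions: second-generation Grubbs catalyst RuCl2(=CHPh)(PCy3)(H2IMes) (5 mol %), ethylene (1 atm), CH2Cl2, rt → 40 °C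
Reagents that add atoms: ethylene C=C
Why: Ethylene–alkyne cross (enyne) metathesis turns the terminal alkyne into the 2-substituted buta-1,3-diene; free hydroxyl groups and the acetate are tolerated and the ethylene atmosphere suppresses secondary metathesis of the diene.

Compound list
1 | 2-methylcyclohex-2-en-1-one | CC1=CCCCC1=O | starting material
2 | (1R)-2-methylcyclohex-2-en-1-ol | O[C@@H]1CCCC=C1C | intermediate
3 | triethyl orthopropionate | CCC(OCC)(OCC)OCC | starting material
4 | mixed ketene acetal (1-ethoxyprop-1-enyl ether of 2; not isolated) | CC=C(OCC)O[C@@H]1CCCC=C1C | intermediate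
5 | ethyl 2-[(1R)-2-methylcyclohex-2-en-1-yl]propanoate (C4 epimers) | CCOC(=O)C(C)[C@H]1CCCC=C1C | intermediate
6 | ethyl 2-[(1R)-2-methyl-4-oxocyclohex-2-en-1-yl]propanoate (C4 epimers) | CCOC(=O)C(C)[C@H]1CCC(=O)C=C1C | intermediate
7 | allyltrimethylsilane | C=CC[Si](C)(C)C | starting material
8 | ethyl 2-[(1R,2S)-2-allyl-2-methyl-4-oxocyclohexyl]propanoate (C4 epimers) | CCOC(=O)C(C)[C@H]1CCC(=O)C[C@]1(C)CC=C | intermediate
9 | ethyl 2-[(1R,2S)-2-(3-bromopropyl)-2-methyl-4-oxocyclohexyl]propanoate (C4 epimers) | CCOC(=O)C(C)[C@H]1CCC(=O)C[C@]1(C)CCCBr | intermediate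
10 | dilithium bis-enolate of 9 (C7=C8–O and C4=C18–O; not isolated) | [Li+].[Li+].CCOC([O-])=C(C)[C@H]1CC=C([O-])C[C@]1(C)CCCBr | intermediate
11 | trans-decalone ester (8-oxo; CO2Et equatorial on C4) | C1[C@]2(C)CCC[C@](C)(C(=O)OCC)[C@H]2CCC1=O | intermediate
12 | decalin enone ester (C6=C7–C8=O) | C1[C@]2(C)CCC[C@](C)(C(=O)OCC)[C@H]2C=CC1=O | intermediate
13 | N,N-dimethylmethyleneiminium iodide | C[N+](C)=C.[I-] | starting material
14 | Mannich base (9-CH2NMe2, C9 open; not isolated) | CN(C)CC1[C@]2(C)CCC[C@](C)(C(=O)OCC)[C@H]2C=CC1=O | intermediate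
15 | methiodide of 14 (not isolated) | C[N+](C)(C)CC1[C@]2(C)CCC[C@](C)(C(=O)OCC)[C@H]2C=CC1=O.[I-] | intermediate
16 | cross-conjugated dienone ester (C9=C11H2) | C=C1[C@]2(C)CCC[C@](C)(C(=O)OCC)[C@H]2C=CC1=O | intermediate
17 | tributyl(propa-1,2-dienyl)stannane | C=C=C[Sn](CCCC)(CCCC)CCCC | starting material
18 | 9-(but-3-ynyl) enone ester | C#CCC[C@H]1[C@]2(C)CCC[C@](C)(C(=O)OCC)[C@H]2C=CC1=O | intermediate
19 | 6,7-epoxy-8-ketone | C#CCC[C@H]1[C@]2(C)CCC[C@](C)(C(=O)OCC)[C@H]2[C@@H]3O[C@@H]3C1=O | intermediate
20 | 6-hydroxy-8-ketone | C#CCC[C@H]1[C@]2(C)CCC[C@](C)(C(=O)OCC)[C@H]2[C@H](O)CC1=O | intermediate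
21 | 6-hydroxy-8(17)-ene | C#CCC[C@H]1[C@]2(C)CCC[C@](C)(C(=O)OCC)[C@H]2[C@H](O)CC1=C | intermediate
22 | 8,17-spiro-epoxide | C#CCC[C@H]1[C@]2(C)CCC[C@](C)(C(=O)OCC)[C@H]2[C@H](O)C[C@@]13CO3 | intermediate
23 | alkyne triol | C#CCC[C@H]1[C@]2(C)CCC[C@](C)(CO)[C@H]2[C@H](O)C[C@]1(C)O | intermediate
24 | alkyne diol 18-acetate | C#CCC[C@H]1[C@]2(C)CCC[C@](C)(COC(C)=O)[C@H]2[C@H](O)C[C@]1(C)O | intermediate
25 | ethylene | C=C | starting material
26 | target | C=CC(=C)CC[C@H]1[C@]2(C)CCC[C@](C)(COC(C)=O)[C@H]2[C@H](O)C[C@]1(C)O | target

Total step count: 16. Longest linear sequence: 16.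

Steps most likely to fail

Step 6. Proton exchange between the two enolates, or incomplete deprotonation of the branched ester, may let the ketone take part (closure of a cyclopentane from C9, or aldol-type self-condensation) before ring A closes. The fallback removes the ketone from play and sets out from 8. Ethane-1,2-diol and TsOH in refluxing benzene give the ethylene ketal F1. 9-BBN, then NaBO3, gives the primary alcohol F2. I2, PPh3 and imidazole give the primary iodide F3. KN(SiMe3)2 in THF (−78 → 0 °C) then closes ring A through the same H-eclipsed enolate to the ketal-protected decalin ester F4. Aqueous HCl in acetone brings the sequence back to 11.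

Step 9. Competing 1,2-addition to the carbonyl group, attack at the endocyclic terminus C6, or oligomerisation of the exocyclic enone under TiCl4 may consume 16. The fallback avoids the methylene ketone altogether and sets out from 12. The C9 dienolate (LiN(i-Pr)2, THF–DMPU, −78 °C) is alkylated directly with 4-(trimethylsilyl)but-3-yn-1-yl trifluoromethanesulfonate, a primary triflate reactive enough for a hindered enolate, to give the silylated butynyl enone F5 as C9 epimers. K2CO3 in MeOH then removes the alkyne silyl group and equilibrates C9 to the equatorial chain, which returns to 18.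

Step 12. Slow methylenation of the hindered C8 ketone may give time for loss of the β-hydroxyl group (dehydration back to the enone) or retro-aldol ring opening. The fallback replaces carbonyl methylenation by addition/elimination and sets out from 20. Et3SiCl and imidazole give the triethylsilyl ether F6. Me3SiCH2MgCl/CeCl3 (excess, THF, −78 → 0 °C) adds to the ketone without enolisation to give the β-hydroxysilane F7. Aqueous HF in MeCN effects Peterson elimination and removes the silyl ether in one operation, which returns to 21.

Further compounds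
F1 | step 6 | ethylene ketal of 8 | CCOC(=O)C(C)[C@H]1CCC2(OCCO2)C[C@]1(C)CC=C
F2 | step 6 | primary alcohol (3-hydroxypropyl on C10, ketal) | CCOC(=O)C(C)[C@H]1CCC2(OCCO2)C[C@]1(C)CCCO
F3 | step 6 | primary iodide (3-iodopropyl on C10, ketal) | CCOC(=O)C(C)[C@H]1CCC2(OCCO2)C[C@]1(C)CCCI
F4 | step 6 | ketal-protected decalin ester (ethylene ketal of 11) | C1[C@]2(C)CCC[C@](C)(C(=O)OCC)[C@H]2CCC13OCCO3
F5 | step 9 | silylated butynyl enone (C9 epimers) | C[Si](C)(C)C#CCCC1[C@]2(C)CCC[C@](C)(C(=O)OCC)[C@H]2C=CC1=O
F6 | step 12 | triethylsilyl ether of 20 | C#CCC[C@H]1[C@]2(C)CCC[C@](C)(C(=O)OCC)[C@H]2[C@H](O[Si](CC)(CC)CC)CC1=O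
F7 | step 12 | β-hydroxysilane (C8 open) | C#CCC[C@H]1[C@]2(C)CCC[C@](C)(C(=O)OCC)[C@H]2[C@H](O[Si](CC)(CC)CC)CC1(O)C[Si](C)(C)C
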